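**Plan**

- Atom labels follow eudesmane numbering: ring A = C1–C5 and C10, ring B = C5–C10, C14 on C10, C15 on C4, the acrylate C11(=C13)–C12 on C7.
- The retrosynthesis cuts, in order: the C3 ester; C11=C13 and the C12 ester (back to a C7–CH2CHO chain, then to a prenyl group); C7–C11 (alkylation of a C8 ketone enolate); C4–C15 (cross-coupling); last, C5–C6 and C9–C10 (Diels–Alder).
- Enabling feature: ring A carries oxygen on C3, a methylated sp2 C4 and the quaternary methyl-bearing C10 next to C5. This is the pattern of 2-methoxy-5-methylbenzoquinone, whose methylated C=C becomes C5–C10; the C8 oxygen of ring B is the oxygen of a 2-silyloxybutadiene.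
- Forward: ring A is bought as the quinone and ring B closes in the cycloaddition. Ring A is then edited (C15 in, C1 oxygen out by carbonyl transposition), and the C7 chain is attached and grown into the acrylate after O8 is acetylated.
- Stereochemistry: C10 from the chiral titanium–binaphthol catalyst; C7 by base equilibration to the equatorial position; C8 and C3 by hydride delivery to the face opposite the axial C14 methyl group.

Key step: step 2

Assumption: the binaphthol titanium complex is taken to shield one face of the chelated quinone; the ligand enantiomer is chosen to deliver the 10R adduct 4.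

**Route**

Step 1
Reactants: 1 but-3-en-2-one (methyl vinyl ketone)
Product: 2 2-(tert-butyldimethylsilyloxy)buta-1,3-diene
Conditions: TBSOTf, Et3N, Et2O, 0 °C to rt
Reagents that add atoms: tert-butyldimethylsilyl trifluoromethanesulfonate, CC(C)(C)[Si](C)(C)OS(=O)(=O)C(F)(F)F
Why: O-Silylation of the enone under soft enolisation (silyl triflate plus amine) is the standard way to 2-silyloxydienes, and the tert-butyldimethylsilyl group is chosen because its enol ether should survive chromatography and the three steps after the cycloaddition; no stereocentre is formed.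

Step 2
Reactants: 3 2-methoxy-5-methyl-1,4-benzoquinone; 2 2-(tert-butyldimethylsilyloxy)buta-1,3-diene
Product: 4 (4aR,8aS)-6-[(tert-butyldimethylsilyl)oxy]-2-methoxy-4a-methyl-4a,5,8,8a-tetrahydronaphthalene-1,4-dione (cis-fused adduct; 10β-methyl and 5β-H; C1 and C4 carbonyls, C3 methoxy, C7=C8 silyl enol ether)
Conditions: TiCl2(O-i-Pr)2 and 1,1'-bi-2-naphthol (20 mol% each, premixed over 4 Å molecular sieves, sieves removed; the ligand antipode that gives the 10R adduct), CH2Cl2, −40 to −20 °C
Reagents that add atoms: none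
Why: The diene adds in a concerted, asynchronous, normal-electron-demand [4+2] cycloaddition to the quinone, which is held as a five-membered chelate between its C4 carbonyl oxygen, its methoxy oxygen and the tetravalent titanium centre. The closest known reaction type is the titanium–binaphthol-catalysed enantioselective quinone Diels–Alder reaction, together with the chelation-controlled SnCl4-promoted cycloadditions of this same quinone. Ring B closes in an intermolecular [4+2] annulation in which C9–C10 and C5–C6 form suprafacially on one face of the C5=C10 alkene, so the six-membered ring is formed cis-fused and as its C7=C8 silyl enol ether. C10 is set by the binaphthol ligand, which screens one face of the chelated quinone, and C5 follows from the suprafacial addition (it is erased in step 3). Site selectivity for C5=C10 over C2=C3 comes from the methoxy group, which makes its own alkene an unreactive vinylogous ester, and regioselectivity (C9 to C10) from the chelate, which makes C4=O the activating carbonyl and C10 its electrophilic β-carbon, matched with the nucleophilic CH2 terminus next to the silyloxy carbon. Enantiofacial selectivity is the one property not built into the substrate and rests on the catalyst.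

Step 3
Reactants: 4 cis-fused adduct
Product: 6 (R)-6-[(tert-butyldimethylsilyl)oxy]-2-methoxy-4a-methyl-4-oxo-4,4a,5,8-tetrahydronaphthalen-1-yl trifluoromethanesulfonate (C4 dienyl triflate with C4=C5), via potassium C5-enolate 5 (not isolated)
Conditions: KN(SiMe3)2, THF, −78 °C; then PhNTf2, −78 to 0 °C
Reagents that add atoms: N-phenylbis(trifluoromethanesulfonimide), O=S(=O)(N(c1ccccc1)S(=O)(=O)C(F)(F)F)C(F)(F)F
Why: Enol triflate formation: C5–H, α to the C4 ketone, is the only acidic proton of 4 (C10 is quaternary, so the enolate cannot aromatise), and O-sulfonylation of enolate 5 erases the C5 stereocentre on purpose while fixing the future C4=C5 double bond and turning C4 into a cross-coupling site.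

Step 4
Reactants: 6 C4 dienyl triflate
Product: 7 (R)-7-[(tert-butyldimethylsilyl)oxy]-3-methoxy-4,8a-dimethyl-8,8a-dihydronaphthalen-1(5H)-one (C1 ketone, C2=C3(OMe), C4(Me)=C5)
Conditions: MeZnCl, Pd(PPh3)4 (5 mol%), THF, 0 °C to rt
Reagents that add atoms: methylzinc chloride, C[Zn]Cl
Why: Negishi cross-coupling of an electron-poor alkenyl triflate under zerovalent palladium catalysis brings in C15, the methylzinc reagent being too unreactive to add to the vinylogous ester carbonyl or to disturb the silyl enol ether, and no stereocentre is touched.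

Step 5
Reactants: 7 methylated 2,4-dienone
Product: 9 (S)-1,4a-dimethyl-4a,5,7,8-tetrahydronaphthalene-2,6-dione (1,4-dien-3-one with free C8 ketone), via methoxy dienol 8 (not isolated)
Conditions: i-Bu2AlH, CH2Cl2, −78 °C; then 1 M HCl, THF, 0 °C to rt
Reagents that add atoms: water, O
Why: Stork–Danheiser carbonyl transposition: 1,2-reduction of the vinylogous ester carbonyl gives dienol 8, which in dilute acid ionises at C1 to a methoxy-stabilised pentadienyl cation that water captures at C3, so the C1 oxygen leaves, C3 becomes the ketone of a cross-conjugated dienone, and the same acid hydrolyses the silyl enol ether to the C8 ketone without creating a stereocentre.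

Step 6
Reactants: 9 dienone–ketone; 10 1-bromo-3-methylbut-2-ene (prenyl bromide)
Product: 13 (4aS,7S)-1,4a-dimethyl-7-(3-methylbut-2-en-1-yl)-4a,5,7,8-tetrahydronaphthalene-2,6-dione (7β-prenyl ketone), via lithium C7-enolate 11 (not isolated), via C7-epimeric prenyl ketones 12 (not isolated)
Conditions: LiN(i-Pr)2, THF, −78 °C; 10, −78 to −20 °C; then K2CO3, MeOH, rt
Reagents that add atoms: none
Why: Kinetic enolate alkylation (SN2 on an allylic bromide): the dienone has no α-hydrogen and C9 is neopentylic, so deprotonation should occur at C7, and the subsequent base equilibration through the C8 enolate places the new chain equatorial on ring B (7β, on the same face as C14), which sets C7 under thermodynamic control.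

Step 7
Reactants: 13 7β-prenyl ketone
Product: 14 (4aS,6R,7S)-6-hydroxy-1,4a-dimethyl-7-(3-methylbut-2-en-1-yl)-5,6,7,8-tetrahydronaphthalen-2(4aH)-one (8β-alcohol)
Conditions: NaBH4, MeOH/CH2Cl2, −20 °C
Reagents that add atoms: none
Why: Chemoselective borohydride reduction of a saturated ketone beside a cross-conjugated dienone (the selectivity known from steroidal 1,4-dien-3-ones carrying a second ketone), with hydride arriving on the α face because the β face of C8 is screened by the syn-axial C14 methyl group, which gives the axial 8β-alcohol cis to the C7 chain.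

Step 8
Reactants: 14 8β-alcohol
Product: 15 (4aS,6R,7S)-1,4a-dimethyl-7-(3-methylbut-2-en-1-yl)-2-oxo-2,4a,5,6,7,8-hexahydronaphthalen-6-yl acetate (8β-acetate)
Conditions: Ac2O, DMAP, pyridine, CH2Cl2, rt
Reagents that add atoms: acetic anhydride, CC(=O)OC(C)=O
Why: DMAP-catalysed acylation of the hindered axial secondary alcohol caps O8 before any C12 carbonyl exists, so that lactonisation onto O8 cannot occur later, and no stereocentre changes.

Step 9
Reactants: 15 8β-acetate
Product: 16 (4aR,6R,7S)-1,4a-dimethyl-7-(3-methylbut-2-en-1-yl)-2-oxo-2,3,4,4a,5,6,7,8-octahydronaphthalen-6-yl acetate (4-en-3-one)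
Conditions: H2 (1 atm), RhCl(PPh3)3 (5 mol%), benzene/EtOH, rt
Reagents that add atoms: none
Why: Homogeneous hydrogenation with RhCl(PPh3)3 saturates the cis-disubstituted C1=C2 bond of a 1,4-dien-3-one and should leave the tetrasubstituted C4=C5 and the trisubstituted prenyl double bond, the classical dienone-to-enone reduction, with no stereocentre formed.

Step 10
Reactants: 16 4-en-3-one
Product: 18 (4aR,6R,7R)-1,4a-dimethyl-2-oxo-7-(2-oxoethyl)-2,3,4,4a,5,6,7,8-octahydronaphthalen-6-yl acetate (C12 aldehyde), via ozonide 17 (not isolated)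
Conditions: O3, CH2Cl2, −78 °C (Sudan Red 7B end point); then PPh3, −78 °C to rt
Reagents that add atoms: ozone, [O-][O+]=O
Why: Ozonolysis with reductive work-up: the electron-rich trisubstituted prenyl alkene reacts far faster with ozone than the tetrasubstituted, electron-poor C4=C5 enone bond, and the dye end point guards against over-oxidation, so the chain is cut to the C11–C12 aldehyde without touching a stereocentre.

Step 11
Reactants: 18 C12 aldehyde
Product: 19 (4aR,6R,7R)-1,4a-dimethyl-2-oxo-7-(3-oxoprop-1-en-2-yl)-2,3,4,4a,5,6,7,8-octahydronaphthalen-6-yl acetate (α-methylene aldehyde)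
Conditions: aq. CH2O (37%), pyrrolidine (10 mol%), propionic acid (10 mol%), i-PrOH, 45 °C
Reagents that add atoms: formaldehyde, C=O
Why: Amine-catalysed α-methylenation of an α-unbranched aldehyde (enamine Mannich addition to formaldehyde followed by elimination) installs C13 as the exocyclic methylene, the aldehyde forming an enamine far more readily than the hindered C3 enone, and C7, whose hydrogen is only allylic and not acidified by the new enal, should keep its configuration.

Step 12
Reactants: 19 α-methylene aldehyde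
Product: 20 2-[(2R,3R,4aR)-3-acetoxy-4a,8-dimethyl-7-oxo-1,2,3,4,4a,5,6,7-octahydronaphthalen-2-yl]prop-2-enoic acid
Conditions: NaClO2, NaH2PO4, 2-methylbut-2-ene, t-BuOH/H2O, 0 °C to rt
Reagents that add atoms: sodium chlorite, [Na+].[O-]Cl=O
Why: Pinnick oxidation converts the enal into the acrylic acid under buffered conditions that leave the acetate, the enone and the 1,1-disubstituted alkene (protected by the hypochlorite scavenger) untouched.

Step 13
Reactants: 20 acrylic acid
Product: 21 methyl 2-[(2R,3R,4aR)-3-acetoxy-4a,8-dimethyl-7-oxo-1,2,3,4,4a,5,6,7-octahydronaphthalen-2-yl]prop-2-enoate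
Conditions: MeI, K2CO3, DMF, 0 °C to rt
Reagents that add atoms: iodomethane, CI
Why: SN2 O-methylation of the carboxylate with a base too weak to enolise the C3 ketone gives the methyl ester, and because O8 is already acetylated no lactone can form.

Step 14
Reactants: 21 keto methyl ester
Product: 22 methyl 2-[(2R,3R,4aR,7S)-3-acetoxy-7-hydroxy-4a,8-dimethyl-1,2,3,4,4a,5,6,7-octahydronaphthalen-2-yl]prop-2-enoate (3β-alcohol)
Conditions: NaBH4, CeCl3·7H2O, MeOH, −40 °C
Reagents that add atoms: none
Why: Luche 1,2-reduction of the enone: hydride should add to C3 from the α face, opposite the axial C14 methyl group, as with steroidal 4-en-3-ones, to give the pseudo-equatorial 3β-alcohol, while the acrylate and both esters are inert to NaBH4/CeCl3 at low temperature.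

Step 15
Reactants: 22 3β-alcohol; 23 (2E)-3-methylpent-2-enoic acid
Product: 24 methyl 2-[(2R,3R,4aR,7S)-3-acetoxy-4a,8-dimethyl-7-{[(2E)-3-methylpent-2-enoyl]oxy}-1,2,3,4,4a,5,6,7-octahydronaphthalen-2-yl]prop-2-enoate (CNP0118541.1)
Conditions: DCC, DMAP (10 mol%), CH2Cl2, 0 °C to rt
Reagents that add atoms: none
Why: Steglich esterification of the allylic 3β-alcohol with the enoic acid proceeds with retention at C3, and low temperature with only catalytic DMAP is meant to keep the (E)-trisubstituted double bond of the acyl group from isomerising or deconjugating.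

**Compound list**

1 | but-3-en-2-one (methyl vinyl ketone) | CC(=O)C=C | starting material
2 | 2-(tert-butyldimethylsilyloxy)buta-1,3-diene | C=CC(=C)O[Si](C)(C)C(C)(C)C | intermediate
3 | 2-methoxy-5-methyl-1,4-benzoquinone | COC1=CC(=O)C(C)=CC1=O | starting material
4 | (4aR,8aS)-6-[(tert-butyldimethylsilyl)oxy]-2-methoxy-4a-methyl-4a,5,8,8a-tetrahydronaphthalene-1,4-dione | COC1=CC(=O)[C@]2(C)CC(O[Si](C)(C)C(C)(C)C)=CC[C@@H]2C1=O | intermediate
5 | potassium (R)-6-[(tert-butyldimethylsilyl)oxy]-2-methoxy-4a-methyl-4-oxo-4,4a,5,8-tetrahydronaphthalen-1-olate | COC1=CC(=O)[C@]2(C)CC(O[Si](C)(C)C(C)(C)C)=CCC2=C1[O-].[K+] | intermediate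
6 | (R)-6-[(tert-butyldimethylsilyl)oxy]-2-methoxy-4a-methyl-4-oxo-4,4a,5,8-tetrahydronaphthalen-1-yl trifluoromethanesulfonate | COC1=CC(=O)[C@]2(C)CC(O[Si](C)(C)C(C)(C)C)=CCC2=C1OS(=O)(=O)C(F)(F)F | intermediate
7 | (R)-7-[(tert-butyldimethylsilyl)oxy]-3-methoxy-4,8a-dimethyl-8,8a-dihydronaphthalen-1(5H)-one | COC1=CC(=O)[C@]2(C)CC(O[Si](C)(C)C(C)(C)C)=CCC2=C1C | intermediate
8 | (8aR)-7-[(tert-butyldimethylsilyl)oxy]-3-methoxy-4,8a-dimethyl-1,5,8,8a-tetrahydronaphthalen-1-ol (both C1 epimers) | COC1=CC(O)[C@]2(C)CC(O[Si](C)(C)C(C)(C)C)=CCC2=C1C | intermediate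
9 | (S)-1,4a-dimethyl-4a,5,7,8-tetrahydronaphthalene-2,6-dione | CC1=C2CCC(=O)C[C@@]2(C)C=CC1=O | intermediate
10 | 1-bromo-3-methylbut-2-ene (prenyl bromide) | CC(C)=CCBr | starting material
11 | lithium (S)-1,4a-dimethyl-2-oxo-2,4a,5,8-tetrahydronaphthalen-6-olate | CC1=C2CC=C([O-])C[C@@]2(C)C=CC1=O.[Li+] | intermediate
12 | (4aS)-1,4a-dimethyl-7-(3-methylbut-2-en-1-yl)-4a,5,7,8-tetrahydronaphthalene-2,6-dione (both C7 epimers) | CC1=C2CC(CC=C(C)C)C(=O)C[C@@]2(C)C=CC1=O | intermediate
13 | (4aS,7S)-1,4a-dimethyl-7-(3-methylbut-2-en-1-yl)-4a,5,7,8-tetrahydronaphthalene-2,6-dione | CC1=C2C[C@H](CC=C(C)C)C(=O)C[C@@]2(C)C=CC1=O | intermediate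
14 | (4aS,6R,7S)-6-hydroxy-1,4a-dimethyl-7-(3-methylbut-2-en-1-yl)-5,6,7,8-tetrahydronaphthalen-2(4aH)-one | CC1=C2C[C@H](CC=C(C)C)[C@H](O)C[C@@]2(C)C=CC1=O | intermediate
15 | (4aS,6R,7S)-1,4a-dimethyl-7-(3-methylbut-2-en-1-yl)-2-oxo-2,4a,5,6,7,8-hexahydronaphthalen-6-yl acetate | CC1=C2C[C@H](CC=C(C)C)[C@H](OC(C)=O)C[C@@]2(C)C=CC1=O | intermediate
16 | (4aR,6R,7S)-1,4a-dimethyl-7-(3-methylbut-2-en-1-yl)-2-oxo-2,3,4,4a,5,6,7,8-octahydronaphthalen-6-yl acetate | CC1=C2C[C@H](CC=C(C)C)[C@H](OC(C)=O)C[C@@]2(C)CCC1=O | intermediate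
17 | (4aR,6R,7R)-7-[(5,5-dimethyl-1,2,4-trioxolan-3-yl)methyl]-1,4a-dimethyl-2-oxo-2,3,4,4a,5,6,7,8-octahydronaphthalen-6-yl acetate (ozonide, both epimers at the trioxolane carbon) | CC1=C2C[C@H](CC3OOC(C)(C)O3)[C@H](OC(C)=O)C[C@@]2(C)CCC1=O | intermediate
18 | (4aR,6R,7R)-1,4a-dimethyl-2-oxo-7-(2-oxoethyl)-2,3,4,4a,5,6,7,8-octahydronaphthalen-6-yl acetate | CC1=C2C[C@H](CC=O)[C@H](OC(C)=O)C[C@@]2(C)CCC1=O | intermediate
19 | (4aR,6R,7R)-1,4a-dimethyl-2-oxo-7-(3-oxoprop-1-en-2-yl)-2,3,4,4a,5,6,7,8-octahydronaphthalen-6-yl acetate | C=C(C=O)[C@H]1CC2=C(C)C(=O)CC[C@]2(C)C[C@H]1OC(C)=O | intermediate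
20 | 2-[(2R,3R,4aR)-3-acetoxy-4a,8-dimethyl-7-oxo-1,2,3,4,4a,5,6,7-octahydronaphthalen-2-yl]prop-2-enoic acid | C=C(C(=O)O)[C@H]1CC2=C(C)C(=O)CC[C@]2(C)C[C@H]1OC(C)=O | intermediate
21 | methyl 2-[(2R,3R,4aR)-3-acetoxy-4a,8-dimethyl-7-oxo-1,2,3,4,4a,5,6,7-octahydronaphthalen-2-yl]prop-2-enoate | C=C(C(=O)OC)[C@H]1CC2=C(C)C(=O)CC[C@]2(C)C[C@H]1OC(C)=O | intermediate
22 | methyl 2-[(2R,3R,4aR,7S)-3-acetoxy-7-hydroxy-4a,8-dimethyl-1,2,3,4,4a,5,6,7-octahydronaphthalen-2-yl]prop-2-enoate | C=C(C(=O)OC)[C@H]1CC2=C(C)[C@@H](O)CC[C@]2(C)C[C@H]1OC(C)=O | intermediate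
23 | (2E)-3-methylpent-2-enoic acid | CC/C(C)=C/C(=O)O | starting material
24 | methyl 2-[(2R,3R,4aR,7S)-3-acetoxy-4a,8-dimethyl-7-{[(2E)-3-methylpent-2-enoyl]oxy}-1,2,3,4,4a,5,6,7-octahydronaphthalen-2-yl]prop-2-enoate (CNP0118541.1) | C=C(C(=O)OC)[C@H]1CC2=C(C)[C@@H](OC(=O)/C=C(\C)CC)CC[C@]2(C)C[C@H]1OC(C)=O | target

**Step count and risks**

Total step count: 15. Longest linear sequence: 15 steps (1 to 24).

Steps most likely to fail:

1. Step 2. The trisubstituted quinone alkene and this diene have not been paired under the titanium–binaphthol catalyst, so poor enantiofacial discrimination, or slow turnover with erosion by the uncatalysed background reaction, is the main danger. Fallback: give up catalytic induction. From 2 and 3, the achiral chelating promoter SnCl4 (CH2Cl2, −78 °C), which is known to enforce the same site and regiochemistry with this quinone, should give the racemic cis adduct, that is 4 together with the (4aS,8aR)-enantiomer F1. Preparative chromatography on a chiral stationary phase (supercritical CO2/i-PrOH) removes F1, and the route is rejoined at 4.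

2. Step 6. Competing deprotonation at C9 or at the γ-position C6 of the dienone, over-alkylation, or incomplete equilibration at C7 may spoil the regio- and stereochemical outcome. Fallback: use the regiochemistry that the cycloaddition already wrote into the C7=C8 enol ether. From 7, reduction with i-Bu2AlH as in step 5 gives dienol 8, which is hydrolysed under buffered conditions that spare the silyl enol ether (oxalic acid, wet THF, 0 °C) to the dienone silyl enol ether F2. Fluoride-triggered regiospecific alkylation (tris(dimethylamino)sulfonium difluorotrimethylsilicate, prenyl bromide 10, THF, −78 to 0 °C) then releases the enolate only at C7 and should give the alkylated ketones 12, which are equilibrated with K2CO3/MeOH to 13 as in the main route.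

3. Step 9. The prenyl double bond may be reduced alongside C1=C2, or the hindered C1=C2 bond may react too slowly to allow a clean stop. Fallback: remove the competing alkene before hydrogenation. From 15, ozonolysis (O3, CH2Cl2, −78 °C; then PPh3) should give, through the ozonide F3, the dienone aldehyde F4. Acetalisation (HC(OMe)3, pyridinium p-toluenesulfonate, MeOH) gives the dimethyl acetal F5, hydrogenation (H2, RhCl(PPh3)3) the enone acetal F6, and mild aqueous acid (pyridinium p-toluenesulfonate, acetone/H2O) returns aldehyde 18.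

**Further compounds**

F1 | step 2 | (4aS,8aR)-6-[(tert-butyldimethylsilyl)oxy]-2-methoxy-4a-methyl-4a,5,8,8a-tetrahydronaphthalene-1,4-dione (enantiomer of 4) | COC1=CC(=O)[C@@]2(C)CC(O[Si](C)(C)C(C)(C)C)=CC[C@H]2C1=O
F2 | step 6 | (S)-6-[(tert-butyldimethylsilyl)oxy]-1,4a-dimethyl-4a,5-dihydronaphthalen-2(8H)-one | CC1=C2CC=C(O[Si](C)(C)C(C)(C)C)C[C@@]2(C)C=CC1=O
F3 | step 9 | (4aS,6R,7R)-7-[(5,5-dimethyl-1,2,4-trioxolan-3-yl)methyl]-1,4a-dimethyl-2-oxo-2,4a,5,6,7,8-hexahydronaphthalen-6-yl acetate (ozonide, both epimers at the trioxolane carbon) | CC1=C2C[C@H](CC3OOC(C)(C)O3)[C@H](OC(C)=O)C[C@@]2(C)C=CC1=O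
F4 | step 9 | (4aS,6R,7R)-1,4a-dimethyl-2-oxo-7-(2-oxoethyl)-2,4a,5,6,7,8-hexahydronaphthalen-6-yl acetate | CC1=C2C[C@H](CC=O)[C@H](OC(C)=O)C[C@@]2(C)C=CC1=O
F5 | step 9 | (4aS,6R,7R)-7-(2,2-dimethoxyethyl)-1,4a-dimethyl-2-oxo-2,4a,5,6,7,8-hexahydronaphthalen-6-yl acetate | CC1=C2C[C@H](CC(OC)OC)[C@H](OC(C)=O)C[C@@]2(C)C=CC1=O
F6 | step 9 | (4aR,6R,7R)-7-(2,2-dimethoxyethyl)-1,4a-dimethyl-2-oxo-2,3,4,4a,5,6,7,8-octahydronaphthalen-6-yl acetate | CC1=C2C[C@H](CC(OC)OC)[C@H](OC(C)=O)C[C@@]2(C)CCC1=O
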